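The pyran carbon C3′ of the B ring sits between the furan oxygen on C2′ and the pyran oxygen on C4′, and O‑C2′ lies para to the 5′‑OH, so the B ring is a masked alkoxy‑p‑benzoquinone. The 2,2‑dimethyl‑2H‑pyran is therefore annulated first, on 2,5‑dimethoxyphenol. Its only free ortho carbon takes up 3‑methylbut‑2‑enal in one boron‑templated operation (ortho C‑alkylation, o‑quinone methide, oxa‑6π closure) that forms both the aryl–CH= and the O–CMe2 bond. Oxidative demethylation then gives a chromenequinone. A Nenitzescu‑type union with the A‑ring enaminone builds the benzofuran, and a dehydrogenative C–O closure completes the pyranone.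

Key step: step 1

Remark: the target has no stereocentre. Locants C2–C8a (pyranone and A ring) and C1′–C6′ (B ring) follow isoflavonoid numbering; "chroman" means 3,4‑dihydro‑2H‑chromene.

Step 1
Reactants: 1 2,5-dimethoxyphenol; 2 3-methylbut-2-enal
Product: 5 5,8-dimethoxy-2,2-dimethyl-2H-chromene, via benzodioxaborin 3 (not isolated), via o-quinone methide 4 (not isolated)
Conditions: PhB(OH)2 (1.1 equiv), AcOH, toluene, reflux, Dean–Stark
Reagents that add atoms: none
Why: Phenylboronic acid condenses with the phenol O–H of 1 and with the aldehyde of 2 and delivers the carbonyl carbon to the ortho carbon C6 within a six-membered boron template, so the aryl C–CH bond forms ortho-specifically and gives 3. On heating, 3 fragments (retro-[4+2], release of the boronic acid) to o-quinone methide 4, whose 1-oxatriene closes by a thermal disrotatory oxa-6π electrocyclisation that makes the O–CMe2 bond and restores the arene. The closest known reaction type is the boronic-acid-mediated phenol/enal synthesis of 2,2-dimethylchromenes (formal [3+3] annulation). The pyran ring closes by 6π electrocyclisation and no stereocentre is formed. The selectivity needed is ortho instead of para C-alkylation at a single site: the boron tether enforces ortho attack, C2 is blocked by OMe, and C6, flanked by OH and OMe, is the only free ortho carbon. The same template secures 1,2-addition to the enal over conjugate addition.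

Step 2
Reactants: 5 5,8-dimethoxy-2,2-dimethyl-2H-chromene
Product: 6 2,2-dimethyl-2H-chromene-5,8-dione
Conditions: CAN (2.5 equiv), MeCN–H2O, 0 °C
Reagents that add atoms: water, O
Why: Oxidative demethylation of a hydroquinone dimethyl ether by cerium(IV) (two one-electron oxidations, water adding at the ipso carbons and methanol leaving) should give the p-quinone, and the short reaction at 0 °C should leave the styrene-type pyran double bond untouched.

Step 3
Reactants: 7 2,4,6-trihydroxyacetophenone
Product: 8 1-[4-(benzyloxy)-2,6-dihydroxyphenyl]ethanone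
Conditions: BnBr (1.0 equiv), K2CO3 (1.0 equiv), acetone, rt
Reagents that add atoms: benzyl bromide, BrCc1ccccc1
Why: Williamson etherification should be selective for the 4-OH, which is the most acidic and the only non-chelated hydroxyl (para to the acetyl group, the 2- and 6-OH being hydrogen-bonded to the carbonyl), when one equivalent of base and halide is used.

Step 4
Reactants: 8 1-[4-(benzyloxy)-2,6-dihydroxyphenyl]ethanone
Product: 9 1-[5-(benzyloxy)-7-hydroxy-2,2-dimethylchroman-8-yl]ethanone
Conditions: isoprene (1.3 equiv), Amberlyst 15, THF–heptane, 65 °C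
Reagents that add atoms: isoprene, C=CC(C)=C
Why: Acid-catalysed Friedel–Crafts prenylation followed by Markovnikov hydroalkoxylation (chroman annulation of a phenol with isoprene) should place the ring oxygen ortho to the acetyl group, because C3 and C5 are equivalent and the tertiary cation of the new prenyl group can only be trapped by the neighbouring free 2-OH (the other neighbour is the benzyl ether); limiting the diene keeps the reaction at one annulation.

Step 5
Reactants: 9 1-[5-(benzyloxy)-7-hydroxy-2,2-dimethylchroman-8-yl]ethanone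
Product: 10 1-(5,7-dihydroxy-2,2-dimethylchroman-8-yl)ethanone
Conditions: H2 (1 atm), 10% Pd/C, EtOAc, rt
Reagents that add atoms: none
Why: Hydrogenolysis of the benzyl aryl ether over palladium, run before any C=C bond is in the molecule, should free the 5-OH while the chelated aryl ketone and the chroman stay inert under these mild conditions.

Step 6
Reactants: 10 1-(5,7-dihydroxy-2,2-dimethylchroman-8-yl)ethanone
Product: 11 1-[5,7-dihydroxy-2,2-dimethyl-6-(3-methylbut-2-enyl)chroman-8-yl]ethanone
Conditions: prenyl bromide (1.1 equiv), 10% aq KOH, 0 °C to rt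
Reagents that add atoms: prenyl bromide, CC(C)=CCBr
Why: C-Alkylation of an acylphloroglucinol-type phenoxide in aqueous alkali (ambident anion, soft allylic halide, hydrogen-bonding solvent favouring carbon) should occur at C6, the only unsubstituted ring carbon, which lies between the two hydroxyl groups.

Step 7
Reactants: 11 1-[5,7-dihydroxy-2,2-dimethyl-6-(3-methylbut-2-enyl)chroman-8-yl]ethanone
Product: 12 (E)-3-(dimethylamino)-1-[5,7-dihydroxy-2,2-dimethyl-6-(3-methylbut-2-enyl)chroman-8-yl]prop-2-en-1-one
Conditions: t-BuOCH(NMe2)2 (2 equiv), toluene, 80 °C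
Reagents that add atoms: tert-butoxybis(dimethylamino)methane, CC(C)(C)OC(N(C)C)N(C)C
Why: Condensation of the acetyl CH3 with an aminal ester (Bredereck's reagent) should give the (E)-enaminone, and this reagent is chosen over DMF dimethyl acetal because it cannot methylate the free phenols.

Step 8
Reactants: 12 (E)-enaminone of the A ring; 6 2,2-dimethyl-2H-chromene-5,8-dione
Product: 14 3-aroylbenzofuran (5-hydroxybenzofuran carrying the A-ring ketone on C3 plus the dimethylpyran fused at C6/C7), via aminal 13 (not isolated)
Conditions: AcOH, rt, N2, 6 added slowly (1.0 equiv)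
Reagents that add atoms: none
Why: In this Nenitzescu-type benzofuran synthesis the enaminone α-carbon should add to C6 of quinone 6 (β to the C8 carbonyl, the C5 carbonyl being deactivated as a vinylogous ester by the pyran oxygen), the hydroquinone OH next to the new bond closes on the iminium carbon to aminal 13, and loss of dimethylamine aromatises the furan, so the furan oxygen comes from O5 of the quinone and the para oxygen stays as the free phenol.

Step 9
Reactants: 14 3-aroylbenzofuran
Product: 16 target coumaronochromone CNP0081330.0, via dihydro acetal 15 (not isolated)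
Conditions: DDQ (1.1 equiv), 1,4-dioxane, rt
Reagents that add atoms: none
Why: This is a dehydrogenative cyclisation of the type that converts 2′-hydroxyisoflavones into coumaronochromones: the chelated A-ring OH adds reversibly to C2 of the 3-acylbenzofuran (oxa-Michael addition) to give 15, and DDQ removes the acetal hydride (followed by loss of the C3 proton), which restores the benzofuran and completes the pyranone; one equivalent at room temperature should spare the o-prenylphenol and the pyran double bond.

Compound list
1 | 2,5-dimethoxyphenol | COc1ccc(OC)c(O)c1 | starting material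
2 | 3-methylbut-2-enal (prenal) | CC(C)=CC=O | starting material
3 | 5,8-dimethoxy-4-(2-methylprop-1-enyl)-2-phenyl-4H-1,3,2-benzodioxaborinine (racemic, not isolated) | COc1ccc(OC)c2c1C(C=C(C)C)OB(c1ccccc1)O2 | intermediate
4 | 2,5-dimethoxy-6-(3-methylbut-2-enylidene)cyclohexa-2,4-dien-1-one (o-quinone methide, not isolated, alkene geometry not defined) | COC1=CC=C(OC)C(=O)C1=CC=C(C)C | intermediate
5 | 5,8-dimethoxy-2,2-dimethyl-2H-chromene | COc1ccc(OC)c2c1C=CC(C)(C)O2 | intermediate
6 | 2,2-dimethyl-2H-chromene-5,8-dione | CC1(C)C=CC2=C(O1)C(=O)C=CC2=O | intermediate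
7 | 2,4,6-trihydroxyacetophenone | CC(=O)c1c(O)cc(O)cc1O | starting material
8 | 1-[4-(benzyloxy)-2,6-dihydroxyphenyl]ethanone | CC(=O)c1c(O)cc(OCc2ccccc2)cc1O | intermediate
9 | 1-[5-(benzyloxy)-7-hydroxy-2,2-dimethylchroman-8-yl]ethanone | CC(=O)c1c(O)cc(OCc2ccccc2)c2c1OC(C)(C)CC2 | intermediate
10 | 1-(5,7-dihydroxy-2,2-dimethylchroman-8-yl)ethanone | CC(=O)c1c(O)cc(O)c2c1OC(C)(C)CC2 | intermediate
11 | 1-[5,7-dihydroxy-2,2-dimethyl-6-(3-methylbut-2-enyl)chroman-8-yl]ethanone | CC(=O)c1c(O)c(CC=C(C)C)c(O)c2c1OC(C)(C)CC2 | intermediate
12 | (E)-3-(dimethylamino)-1-[5,7-dihydroxy-2,2-dimethyl-6-(3-methylbut-2-enyl)chroman-8-yl]prop-2-en-1-one | CN(C)/C=C/C(=O)c1c(O)c(CC=C(C)C)c(O)c2c1OC(C)(C)CC2 | intermediate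
13 | N,O-aminal: 2-(dimethylamino)-2,3-dihydrobenzofuran-5-ol with the A-ring aroyl group on C3 and a 2,2-dimethyl-2H-pyran fused at C6 (O) and C7 (CH=); not isolated, relative configuration at C2/C3 not defined | CN(C)C1Oc2c(cc(O)c3OC(C)(C)C=Cc23)C1C(=O)c1c(O)c(CC=C(C)C)c(O)c2c1OC(C)(C)CC2 | intermediate
14 | 3-aroylbenzofuran: 5-hydroxybenzofuran with C2–H free, on C3 the ketone to the 5,7-dihydroxy-2,2-dimethyl-6-(3-methylbut-2-enyl)chroman-8-yl group, and a 2,2-dimethyl-2H-pyran fused at C6 (O) and C7 (CH=) | CC(C)=CCc1c(O)c2c(c(C(=O)c3coc4c3cc(O)c3c4C=CC(C)(C)O3)c1O)OC(C)(C)CC2 | intermediate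
15 | ring-closed O,O-acetal: 2,3-dihydro form of 16 (H on C2 and C3 of the pyranone, cis ring fusion expected, racemic, not isolated) | CC(C)=CCc1c(O)c2c(c3C(=O)C4C(Oc13)Oc1c3c(c(O)cc14)OC(C)(C)C=C3)OC(C)(C)CC2 | intermediate
16 | CNP0081330.0: benzofuro[2,3-b]chromen-4-one (coumaronochromone) with 7-OH, 8-(3-methylbut-2-enyl), a 2,2-dimethyl-3,4-dihydro-2H-pyran fused at C5 (O) and C6 (CH2), 5′-OH, and a 2,2-dimethyl-2H-pyran fused at C3′ (CH=) and C4′ (O) | CC(C)=CCc1c(O)c2c(c3c(=O)c4c(oc13)oc1c3c(c(O)cc14)OC(C)(C)C=C3)OC(C)(C)CC2 | target

Total steps: 9 (steps 1–2 and steps 3–7 are parallel branches). Longest linear sequence: 7 steps (steps 3 to 9, from 7).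

Steps most likely to fail

Step 8. The o-hydroxyaryl enaminone may ring-close with loss of dimethylamine to the 3-unsubstituted chromone before the C–C bond forms, and the hydroquinone adduct may exchange redox state with unreacted quinone. Conjugate addition at C7 of the quinone would also erode regioselectivity. The fallback removes the free ortho-hydroxyl so that the enaminone is a plain aryl enaminone, the standard substrate of the Nenitzescu benzofuran synthesis. It sets out from 11 and comes back at 14. Compound 11 would be treated with NaH and MOMCl in DMF at 0 °C to give 1-[5,7-bis(methoxymethoxy)-2,2-dimethyl-6-(3-methylbut-2-enyl)chroman-8-yl]ethanone F1. Condensation with t-BuOCH(NMe2)2 in toluene at 90 °C should give the bis-MOM enaminone F2. Reaction with 6 in AcOH at rt should give the bis-MOM 3-aroylbenzofuran F3. Both acetals would then be removed with dilute HCl in MeOH at 40 °C to give 14.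

Step 9. Electron transfer from the B-ring p-alkoxyphenol to DDQ, or dehydrogenative pyran closure of the A-ring o-prenylphenol, may compete with hydride removal from the ring-closed acetal. The fallback masks the two oxidisable phenols. It sets out from 14 and comes back at 16. Ac2O in pyridine at rt should acylate the two non-chelated hydroxyls and leave the chelated one free, giving the 7,5′-di-O-acetate of the aroylbenzofuran F4. DDQ in dioxane at 60 °C should then close and dehydrogenate to the di-O-acetate of the coumaronochromone F5. K2CO3 in MeOH at rt would release 16.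

Step 6. O-alkylation and double alkylation of the ambident phenoxide may outrun C-alkylation at C6. The fallback installs the prenyl group by a sigmatropic route. It sets out from 10 and comes back at 11. 3-Chloro-3-methylbut-1-yne with K2CO3, KI and catalytic CuI in acetone at 50 °C should alkylate only the non-chelated 5-OH, giving the 2-methylbut-3-yn-2-yl ether F6. Semihydrogenation (H2, Lindlar catalyst, quinoline, EtOAc) should give the 2-methylbut-3-en-2-yl ether F7. Heating in N,N-diethylaniline at 130 °C should bring about an aromatic Claisen rearrangement to the only free ortho carbon, C6, and give 11.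

Further compounds
F1 | step 8 | 1-[5,7-bis(methoxymethoxy)-2,2-dimethyl-6-(3-methylbut-2-enyl)chroman-8-yl]ethanone | CC(=O)c1c(OCOC)c(CC=C(C)C)c(OCOC)c2c1OC(C)(C)CC2
F2 | step 8 | (E)-3-(dimethylamino)-1-[5,7-bis(methoxymethoxy)-2,2-dimethyl-6-(3-methylbut-2-enyl)chroman-8-yl]prop-2-en-1-one | CN(C)/C=C/C(=O)c1c(OCOC)c(CC=C(C)C)c(OCOC)c2c1OC(C)(C)CC2
F3 | step 8 | bis(methoxymethyl) ether of 14 (both A-ring hydroxyls as OMOM) | CC(C)=CCc1c(OCOC)c2c(c(C(=O)c3coc4c3cc(O)c3c4C=CC(C)(C)O3)c1OCOC)OC(C)(C)CC2
F4 | step 9 | di-O-acetate of 14 (A-ring non-chelated OH and benzofuran 5-OH acetylated) | CC(C)=CCc1c(OC(C)=O)c2c(c(C(=O)c3coc4c3cc(OC(C)=O)c3c4C=CC(C)(C)O3)c1O)OC(C)(C)CC2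
F5 | step 9 | 7,5′-di-O-acetate of 16 | CC(C)=CCc1c(OC(C)=O)c2c(c3c(=O)c4c(oc13)oc1c3c(c(OC(C)=O)cc14)OC(C)(C)C=C3)OC(C)(C)CC2
F6 | step 6 | 1-[7-hydroxy-2,2-dimethyl-5-(2-methylbut-3-yn-2-yloxy)chroman-8-yl]ethanone | CC(=O)c1c(O)cc(OC(C)(C)C#C)c2c1OC(C)(C)CC2
F7 | step 6 | 1-[7-hydroxy-2,2-dimethyl-5-(2-methylbut-3-en-2-yloxy)chroman-8-yl]ethanone | CC(=O)c1c(O)cc(OC(C)(C)C=C)c2c1OC(C)(C)CC2
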